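**Strategy.** Kushenol G is cut at C8–C1'' and C2''–C3''. The feature exploited is that the sole stereocentre, C2'', stands one methylene (C1'') away from C8 of ring A. Its other saturated branch, C3''–C4''–C5'', stops at the dimethylcarbinol, so C1''–C2'' can come from a vinyl group. One enantioselective palladium conjunctive coupling joins aryl iodide, vinyl and alkylboron. It forms both bonds, sets C2'' and leaves boron there as a configurationally defined stand-in for isopropenyl, which a Zweifel olefination installs afterwards. The precursor pair is 8-iodo-penta-O-MOM-morin and a halide-free lithium alkyl(vinyl)pinacolborate carrying the TES-protected carbinol arm.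

Key step: step 6

Assumption: for alkyl migration the (S_p,S_p) MandyPhos series is taken to give the (S) boronate, so the (R_p,R_p) antipode is specified for (R)-C2''; both antipodes are sold, and oxidising a sample of the boronate to the carbinol followed by Mosher ester analysis would settle the assignment before the route continues.

**Step 1**
Reactants: 1 morin (3,5,7,2',4'-pentahydroxyflavone, dried)
Product: 2 3,5,7,2',4'-pentakis(methoxymethoxy)flavone (penta-O-MOM-morin)
Conditions: NaH (7.5 equiv), MOMCl (7.5 equiv), DMF, 0 °C to rt, argon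
Reagents that add atoms: chloromethyl methyl ether (MOMCl), COCCl
Why: Williamson-type O-alkylation of the five oxyanions: NaH is strong enough to break the 5-OH to C4=O hydrogen bond, the hard electrophile MOMCl reacts on oxygen and not on carbon, and acetal ethers withstand organolithiums, methoxide and iodine yet can later be removed without hydrogenation or strong acid.

**Step 2**
Reactants: 2 penta-O-MOM-morin
Product: 3 8-iodo-3,5,7,2',4'-pentakis(methoxymethoxy)flavone
Conditions: NIS (1.05 equiv), DMF, rt, dark, no acid additive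
Reagents that add atoms: N-iodosuccinimide (NIS), O=C1CCC(=O)N1I
Why: Electrophilic aromatic iodination: in 5-O-alkylated 5,7-dioxygenated flavones NIS in DMF attacks C8, since ring A keeps three oxygen donors against two on ring B and C6 is wedged between two MOM ethers, and leaving out any acid keeps C4=O unprotonated (protonation would switch off ring A in favour of C5') and spares the acetals.

**Step 3**
Reactants: 4 2-methylbut-3-en-2-ol
Product: 5 triethyl[(2-methylbut-3-en-2-yl)oxy]silane
Conditions: TESOTf (1.2 equiv), 2,6-lutidine (1.5 equiv), CH2Cl2, 0 °C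
Reagents that add atoms: triethylsilyl triflate (TESOTf), CC[Si](CC)(CC)OS(=O)(=O)C(F)(F)F
Why: Silylation of a hindered tertiary alcohol by a silyl triflate with a non-nucleophilic pyridine base; the TES ether removes the proton that would quench vinyllithium and is sturdy enough for chromatography, methoxide and 60 °C.

**Step 4**
Reactants: 5 TES ether of 2-methylbut-3-en-2-ol
Product: 6 pinacol [3-methyl-3-(triethylsilyloxy)butyl]boronate
Conditions: HBpin (1.2 equiv), [Ir(cod)Cl]2 (1.5 mol%), dppm (3 mol%), CH2Cl2, rt
Reagents that add atoms: pinacolborane (HBpin), [H]B1OC(C)(C)C(C)(C)O1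
Why: Iridium-catalysed anti-Markovnikov hydroboration of a terminal alkene with pinacolborane; [Ir(cod)Cl]2 is only active and terminal-selective once the diphosphine dppm is added, and the quaternary allylic carbon excludes alkene migration.

**Step 5**
Reactants: 7 vinyl iodide
Product: 8 vinyllithium (halide-free, titrated THF solution)
Conditions: n-BuLi (1.0 equiv), pentane, −78 °C; solid washed with pentane, dissolved in THF, titrated
Reagents that add atoms: n-butyllithium, [Li]CCCC
Why: Iodine–lithium exchange; vinyllithium precipitates from pentane and is washed free of 1-iodobutane, so the reagent carries no lithium halide, whereas a bromide/t-BuLi preparation would bring LiBr, an inhibitor of the cationic palladium species needed in step 6.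

**Step 6**
Reactants: 6 pinacol alkylboronate; 8 vinyllithium; 3 8-iodo-penta-O-MOM-morin
Product: 10 (R)-8-[5-methyl-2-(pinacolatoboryl)-5-(triethylsilyloxy)hexyl]-3,5,7,2',4'-pentakis(methoxymethoxy)flavone, via lithium alkyl(vinyl)pinacolborate 9 (not isolated)
Conditions: 6 (1.5 equiv), 8 (1.45 equiv), THF, 0 °C to rt; then 3 (1.0 equiv), Pd(OAc)2 (5 mol%), (R_P,R'_P)-1,1'-bis[bis(4-methoxy-3,5-dimethylphenyl)phosphino]-2,2'-bis[(S)-α-(dimethylamino)benzyl]ferrocene (MandyPhos ligand, 6 mol%), KOTf (2 equiv), THF, 60 °C
Reagents that add atoms: none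
Why: This is a palladium-catalysed enantioselective conjunctive cross-coupling, and its closest known relatives are the couplings of alkyl(vinyl)borates with aryl halides and triflates under Pd(OAc)2 and MandyPhos ligands. Zerovalent palladium inserts into the C8–I bond, KOTf takes iodide out as insoluble KI so that the divalent arylpalladium stays cationic and binds the vinyl group of 9, the alkyl arm then shifts from boron to the boron-bearing carbon on the face opposite to palladium (C2''–C3''), and reductive elimination from the resulting C1''–palladium species makes the C8–C1'' bond. No ring is formed. C2'' is the only new stereocentre and is controlled by the chiral ferrocenyl bisphosphine alone, which chooses the vinyl face that palladium occupies, because 3, 6 and 8 are all achiral. The step needs the metallate shift to outrun direct vinyl transfer and beta-hydride loss, which the wide-bite-angle ligand and the quick reductive elimination of a crowded aryl group favour, while the iodide (not a bromide) and the raised catalyst loading answer the slow insertion between O1 and 7-OMOM. Because 8 is kept slightly short of 6, no free vinyllithium survives to attack C4=O of ring C, and halide-free 8 adds no further inhibitor.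

**Step 7**
Reactants: 10 (R)-secondary pinacol boronate; 11 2-bromopropene
Product: 15 (R)-8-[2-isopropenyl-5-methyl-5-(triethylsilyloxy)hexyl]-3,5,7,2',4'-pentakis(methoxymethoxy)flavone, via isopropenyllithium 12 (not isolated), via lithium isopropenylborate 13 (not isolated), via beta-iodoalkyl boronate 14 (not isolated)
Conditions: 11 (1.2 equiv), t-BuLi (2.3 equiv), Et2O, −78 °C; added slowly to 10 in THF, −78 °C; I2 (1.3 equiv), THF, −78 °C; NaOMe (3 equiv), MeOH, −78 °C to rt; aq Na2S2O3
Reagents that add atoms: none
Why: Zweifel olefination: at −78 °C the Lewis-acidic boron should capture the one equivalent of isopropenyllithium ahead of C4=O, which is a doubly vinylogous ester shielded by the 3-O- and 5-O-MOM groups, iodine then triggers the 1,2-shift of C2'' from boron to carbon with retention, and methoxide induces anti elimination of boron and iodide, so the (R) configuration is carried over unchanged.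

**Step 8**
Reactants: 15 penta-O-MOM O-TES kushenol G
Product: 18 kushenol G [(R)-8-(5-hydroxy-2-isopropenyl-5-methylhexyl)-3,5,7,2',4'-pentahydroxyflavone], via penta-O-TMS ether 16 (not isolated), via O-TES kushenol G 17 (not isolated)
Conditions: TMSOTf (12 equiv), 2,2'-bipyridyl (18 equiv), MeCN, 0 °C to rt; H2O, rt; HF·pyridine, 0 °C to rt
Reagents that add atoms: none
Why: Silyl triflate/2,2'-bipyridyl cleavage of aryl MOM ethers followed by hydrolysis and fluoride desilylation: each acetal is exchanged for a TMS ether while bipyridyl traps the methoxymethyl cation as a pyridinium salt and buffers all triflic acid, so the isopropenyl group, the tertiary carbinol and the adjacent 7-OH never meet an acid strong enough for chroman closure, dehydration or hydration, and C2'' is not touched.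

**Compound list**
1 | morin | O=c1c(O)c(-c2ccc(O)cc2O)oc2cc(O)cc(O)c12 | starting material
2 | penta-O-MOM-morin | COCOc1cc(OCOC)c2c(=O)c(OCOC)c(-c3ccc(OCOC)cc3OCOC)oc2c1 | intermediate
3 | 8-iodo-penta-O-MOM-morin | COCOc1cc(OCOC)c2c(=O)c(OCOC)c(-c3ccc(OCOC)cc3OCOC)oc2c1I | intermediate
4 | 2-methylbut-3-en-2-ol | C=CC(C)(C)O | starting material
5 | triethyl[(2-methylbut-3-en-2-yl)oxy]silane | C=CC(C)(C)O[Si](CC)(CC)CC | intermediate
6 | pinacol [3-methyl-3-(triethylsilyloxy)butyl]boronate | CC1(C)OB(CCC(C)(C)O[Si](CC)(CC)CC)OC1(C)C | intermediate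
7 | vinyl iodide | C=CI | starting material
8 | vinyllithium | [Li]C=C | intermediate
9 | lithium [3-methyl-3-(triethylsilyloxy)butyl](vinyl)pinacolborate | [Li+].C=C[B-]1(CCC(C)(C)O[Si](CC)(CC)CC)OC(C)(C)C(C)(C)O1 | intermediate
10 | (R)-C2'' pinacol boronate of the 8-alkyl penta-O-MOM flavonol | CC1(C)OB(OC1(C)C)[C@H](CCC(C)(C)O[Si](CC)(CC)CC)Cc1c(OCOC)cc(OCOC)c2c(=O)c(OCOC)c(-c3ccc(OCOC)cc3OCOC)oc12 | intermediate
11 | 2-bromopropene | C=C(C)Br | starting material
12 | isopropenyllithium | [Li]C(C)=C | intermediate
13 | lithium (R)-alkyl(isopropenyl)pinacolborate | [Li+].C=C(C)[B-]1(OC(C)(C)C(C)(C)O1)[C@H](CCC(C)(C)O[Si](CC)(CC)CC)Cc1c(OCOC)cc(OCOC)c2c(=O)c(OCOC)c(-c3ccc(OCOC)cc3OCOC)oc12 | intermediate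
14 | beta-iodoalkyl pinacol boronate, (R) at C2'', mixture at the transient quaternary carbon | ICC(C)(B1OC(C)(C)C(C)(C)O1)[C@H](CCC(C)(C)O[Si](CC)(CC)CC)Cc1c(OCOC)cc(OCOC)c2c(=O)c(OCOC)c(-c3ccc(OCOC)cc3OCOC)oc12 | intermediate
15 | (R)-penta-O-MOM O-TES kushenol G | C=C(C)[C@H](CCC(C)(C)O[Si](CC)(CC)CC)Cc1c(OCOC)cc(OCOC)c2c(=O)c(OCOC)c(-c3ccc(OCOC)cc3OCOC)oc12 | intermediate
16 | (R)-penta-O-TMS O-TES kushenol G | C=C(C)[C@H](CCC(C)(C)O[Si](CC)(CC)CC)Cc1c(O[Si](C)(C)C)cc(O[Si](C)(C)C)c2c(=O)c(O[Si](C)(C)C)c(-c3ccc(O[Si](C)(C)C)cc3O[Si](C)(C)C)oc12 | intermediate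
17 | (R)-O-TES kushenol G | C=C(C)[C@H](CCC(C)(C)O[Si](CC)(CC)CC)Cc1c(O)cc(O)c2c(=O)c(O)c(-c3ccc(O)cc3O)oc12 | intermediate
18 | kushenol G, (R) at C2'' | C=C(C)[C@H](CCC(C)(C)O)Cc1c(O)cc(O)c2c(=O)c(O)c(-c3ccc(O)cc3O)oc12 | target

**Total step count:** 8. **Longest linear sequence:** 5 (steps 1, 2, 6, 7, 8; the boronate arm, steps 3, 4, 6, 7, 8, is equally long).

**Steps most likely to fail**

**Step 6.**
- What may go wrong: oxidative addition between O1 and the 7-O-MOM group may be too slow. Iodide may return to palladium and block alkene binding. Direct vinyl transfer may overtake the metallate shift. Coordination of an ortho acetal oxygen may erode facial selectivity.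
- Fallback, from 9 and 3 back to 10: the asymmetric event is moved away from the flavonol. Borate 9 is treated with I2 and then NaOMe (Zweifel vinylation); the transient racemic beta-iodoalkyl boronate F1 collapses to 5-methyl-5-(triethylsilyloxy)hex-1-ene F2. Platinum-catalysed enantioselective diboration of this unhindered terminal alkene (B2pin2, Pt(dba)3, the suitable antipode of a TADDOL-derived phenylphosphonite, THF, 60 °C) gives the (S)-1,2-bis(pinacolboronate) F3, which already has the spatial arrangement needed at C2''. A Suzuki–Miyaura coupling with 3 (Pd(OAc)2, RuPhos, KOH, THF/H2O, 70 °C) engages only the primary C–B bond, which the neighbouring boronate activates. It yields 10 with a ligand built for hindered aryl halides.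

**Step 7.**
- What may go wrong: addition of the alkenyllithium to C4=O or C2 of ring C may compete with capture by the hindered secondary boron, and surplus iodine may attack ring A.
- Fallback, from 3 and 9 back to 15: carbon replaces oxygen with inversion, and the hard nucleophile is given up. Step 6 is run with the (S_p,S_p) ligand antipode to give the (S)-boronate F4. NaBO3·4H2O in THF/H2O oxidises it with retention to the (S)-carbinol F5, and TsCl, DMAP and pyridine give the (S)-tosylate F6. The soft cuprate (CH2=C(CH3))2CuLi, made from 12 and CuI in Et2O at −30 to 0 °C, displaces the tosylate in an SN2 reaction with inversion. This gives (R)-15 and leaves the fully substituted chromone alone.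

**Step 2.**
- What may go wrong: poor site selectivity, with attack at C6 or at C5' of the resorcinol-type ring B, and double iodination.
- Fallback, from 1 back to 3: ring B is switched off with acyl groups and ring A is switched on with one free phenol. Ac2O and pyridine give morin pentaacetate F7. PhSH and imidazole in NMP remove only the most activated ester and give 3,5,2',4'-tetra-O-acetylmorin F8 with 7-OH free. NIS in DMF then iodinates ortho to that phenol at C8, the usual site in 7-hydroxychromones, and gives the 8-iodo tetraacetate F9. K2CO3 in MeOH under argon gives 8-iodomorin F10, and NaH/MOMCl as in step 1 leads to 3.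

**Further compounds**
F1 | step 6 | pinacol [1-iodo-5-methyl-5-(triethylsilyloxy)hexan-2-yl]boronate (racemic, transient) | ICC(CCC(C)(C)O[Si](CC)(CC)CC)B1OC(C)(C)C(C)(C)O1
F2 | step 6 | 5-methyl-5-(triethylsilyloxy)hex-1-ene | C=CCCC(C)(C)O[Si](CC)(CC)CC
F3 | step 6 | (S)-1,2-bis(pinacolatoboryl)-5-methyl-5-(triethylsilyloxy)hexane | CC1(C)OB(OC1(C)C)[C@H](CCC(C)(C)O[Si](CC)(CC)CC)CB1OC(C)(C)C(C)(C)O1
F4 | step 7 | (S)-enantiomer of boronate 10 | CC1(C)OB(OC1(C)C)[C@@H](CCC(C)(C)O[Si](CC)(CC)CC)Cc1c(OCOC)cc(OCOC)c2c(=O)c(OCOC)c(-c3ccc(OCOC)cc3OCOC)oc12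
F5 | step 7 | (S)-8-[2-hydroxy-5-methyl-5-(triethylsilyloxy)hexyl]-penta-O-MOM-morin | O[C@@H](CCC(C)(C)O[Si](CC)(CC)CC)Cc1c(OCOC)cc(OCOC)c2c(=O)c(OCOC)c(-c3ccc(OCOC)cc3OCOC)oc12
F6 | step 7 | (S)-tosylate of F5 | Cc1ccc(cc1)S(=O)(=O)O[C@@H](CCC(C)(C)O[Si](CC)(CC)CC)Cc1c(OCOC)cc(OCOC)c2c(=O)c(OCOC)c(-c3ccc(OCOC)cc3OCOC)oc12
F7 | step 2 | morin pentaacetate | CC(=O)Oc1cc(OC(C)=O)c2c(=O)c(OC(C)=O)c(-c3ccc(OC(C)=O)cc3OC(C)=O)oc2c1
F8 | step 2 | 3,5,2',4'-tetra-O-acetylmorin | Oc1cc(OC(C)=O)c2c(=O)c(OC(C)=O)c(-c3ccc(OC(C)=O)cc3OC(C)=O)oc2c1
F9 | step 2 | 8-iodo-3,5,2',4'-tetra-O-acetylmorin | Oc1cc(OC(C)=O)c2c(=O)c(OC(C)=O)c(-c3ccc(OC(C)=O)cc3OC(C)=O)oc2c1I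
F10 | step 2 | 8-iodomorin | Oc1cc(O)c2c(=O)c(O)c(-c3ccc(O)cc3O)oc2c1I
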